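Target cannot pile up untouched beside substrate and coupling partner if the steps thought possible run, since each of them has a step onto target. So we ask how much is lost for each fraction of the charge that arrives as target.

| flask | substrate | coupling partner | remark | time |
|---|---|---|---|---|
| eta | 2.0 × 10⁻⁴ M | 0.24 mM | run made earlier |  |
| delta | 2.0 × 10⁻⁴ M | 0.12 mM | run made earlier |  |
| beta | 2.0 × 10⁻⁴ M | 0.18 mM | run made earlier |  |
| zeta | 4.0 × 10⁻⁴ M | 0.24 mM | run made earlier |  |
| birch | 2.0 × 10⁻⁴ M | 0.240 mM | a single well-mixed tank run continuously and read at steady state, 7.50 min in it on average |  |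
| larch | 2.0 × 10⁻⁴ M (fed, over 2.00 min) | 0.240 mM | all but substrate at the start; substrate goes in evenly over 2.00 min, the run ends at 2.5 min | 2.5 min |
| oak | 2.0 × 10⁻⁴ M | 0.240 mM | everything together in a closed stirred flask, run for 2.5 min | 2.5 min |
| maple | 2.0 × 10⁻⁴ M | 0.240 mM | one stirred flow tank at steady state, fed with the mixture as stated, mean residence time 2.5 min |  |

| run | time / min | target / % | over-reaction product / % | side product / % |
|---|---|---|---|---|
| eta | 0.200 | 0.2 | 0 | 0 |
| eta | 0.333 | 0.5 | 0 | 0 |
| eta | 0.500 | 4.2 | 0 | 0 |
| eta | 0.667 | 6.8 | 0 | 0.4 |
| eta | 1.00 | 9.9 | 0.6 | 5.2 |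
| eta | 1.50 | 18.3 | 3.2 | 6.4 |
| eta | 2.50 | 31.8 | 7.2 | 10.9 |
| delta | 0.167 | 0.4 | 1.8 | 0.2 |
| delta | 0.500 | 1.9 | 0.6 | 0 |
| delta | 0.833 | 4.7 | 0 | 0.5 |
| delta | 1.33 | 10.5 | 0.7 | 3.8 |
| delta | 2.00 | 22.0 | 1.2 | 6.8 |
| delta | 2.50 | 24.8 | 0.6 | 8.7 |
| delta | 3.00 | 27.6 | 1.8 | 9.2 |
| beta | 0.250 | 0.4 | 0.6 | 0.8 |
| beta | 0.333 | 2.2 | 0 | 0.6 |
| beta | 0.500 | 2.9 | 0 | 0.3 |
| beta | 0.833 | 7.0 | 0 | 0.3 |
| beta | 1.33 | 13.2 | 1.1 | 3.5 |
| beta | 2.00 | 22.5 | 2.8 | 8.6 |
| beta | 3.00 | 35.0 | 3.6 | 11.9 |
| zeta | 0.250 | 2.4 | 0 | 0.2 |
| zeta | 0.417 | 2.3 | 0.6 | 0 |
| zeta | 0.833 | 7.9 | 0 | 3.6 |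
| zeta | 1.50 | 14.4 | 2.5 | 11.9 |
| zeta | 3.00 | 26.8 | 2.4 | 17.8 |

(each reading ± 1 percentage point)

- a species is counted by the substrate in it: one side product counts as two
- the stated concentrations are those of everything mixed, before any reaction; amounts are the same in each set-up
- steps thought possible: intermediate A <-> intermediate B; substrate + target -> side product; intermediate C <-> intermediate D; coupling partner + intermediate B -> target; substrate -> intermediate A; intermediate B -> intermediate C; coupling partner + target -> over-reaction product
- the feed brings no volume worth counting
- the earlier runs were made in a closed, stirred flask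

- order of the set-ups by the share of target in all that became target or over-reaction product or side product, at the outlet or at the end, highest first (birch / larch / oak / maple)
- share of target in all that became target or over-reaction product or side product, at the outlet or at the end, birch
- share of target in all that became target or over-reaction product or side product, at the outlet or at the end, larch
- share of target in all that became target or over-reaction product or side product, at the outlet or at the end, oak
- share of target in all that became target or over-reaction product or side product, at the outlet or at the end, maple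

Oak has the recipe of the eta run, and the share of target (the selectivity) equals one over one plus the side and over-reaction losses per target. The first way reads eta's last row at 2.50 min: side product per target is 0.343, over-reaction product per target is 0.226, and the share is 63.7 %.

The second way uses other runs. Side loss per target goes with the substrate and over-reaction loss per target with the coupling partner, while the first-order step takes the same fraction of substrate at either charge. So we scale the last rows, read later, at 3.00 min. Zeta, scaled down to oak's substrate, gives 0.332, which agrees with eta. Beta, scaled up to oak's partner, gives 0.137, and delta gives 0.130, both less than eta's figure.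

The ways part there, and the one that cheats is eta's single over-reaction reading, 2.8 percentage points above the scaled value against a scatter of 1 point. We therefore commit to 0.469 as the loss ratio, the fraction of the charge lost to side and over-reaction product per fraction in target, which makes oak's share 68.1 %. Larch, maple and birch differ in vessel or feed from the earlier runs, so our reckoning stops at oak.

The forecast gave oak > larch > maple > birch, with oak 65 % (61 % to 69 %), larch 62 % (53 % to 71 %), maple 45 % (37 % to 53 %) and birch 33 % (25 % to 42 %), on the ground that “Oak is simply the eta run at 2.5 min, giving about 65%.”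

The simulation gives oak > larch > maple > birch: oak 66.3 %, larch 63.4 %, maple 41.4 %, birch 33.9 %.

    intermediate A ⇌ intermediate B (K = 0.370, k = 0.0110 s⁻¹)
    substrate + target → side product (k = 69.0 M⁻¹ s⁻¹)
    intermediate C ⇌ intermediate D (K = 0.350, k = 0.270 s⁻¹)
    coupling partner + intermediate B → target (k = 550 M⁻¹ s⁻¹)
    substrate → intermediate A (k = 0.0160 s⁻¹)
    intermediate B → intermediate C (k = 0.0150 s⁻¹)
    coupling partner + target → over-reaction product (k = 12.0 M⁻¹ s⁻¹)

Oak's loss ratio at 2.50 min comes to 0.508, beside our 0.469. The neighbouring flask is oak with substrate cut to 1.2 × 10⁻⁴ M. Our rule scales the side part to 0.199 and keeps the over-reaction part at 0.137, which gives a share of 74.9 %. That flask holds 33.8 % target, 5.58 % over-reaction product and 7.50 % side product, each of its own charge, a share of 72.1 %.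

The data come from a simulation for substances that don't exist; noise was put on by code.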